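**Strategy.** Ring D carries five contiguous oxygens (C1–C5) beside a single C6–H. It is therefore disconnected to a squarate, which supplies C2–C5 with their oxygens, and a 2-aryloxyvinyl unit, which supplies C6 and C1 already bonded to the ring C oxygen. Heating the 4-[(Z)-2-aryloxyethenyl]-2,3,4-trimethoxycyclobutenone 17 opens the four-membered ring to a dienylketene that closes ring D through the new C1–C2 bond and leaves only the C2 hydroxyl unprotected, ready for ring E. The A-B-C aryl ether comes from two fluoride displacement/Dakin cycles, and the precursor from acetylide addition to dimethyl squarate, O-methylation and cis-semihydrogenation. Chan–Lam arylation and global demethylation finish the target.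

Key step: step 8

Remark on the chemistry: the enol ether is carried as the Z isomer, because an (E)-2-aryloxyvinyllithium holds lithium anti to the aryloxy group and would expel aryloxide, whereas the acetylide/semihydrogenation sequence needs no vinyl anion and the ketene closure accepts either geometry; compounds 1, 2 and 6 are taken as catalogue chemicals.

Rings are lettered A to E from the 2,4,6-trioxygenated end to the 3,4,5-trioxygenated end. Ar stands for the A-B-C aryl group 4-[2,4-dimethoxy-6-(2,4,6-trimethoxyphenoxy)phenoxy]-2,6-dimethoxyphenyl.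

Step 1
Reactants: 1 ring A phenol (2,4,6-trimethoxyphenol); 2 ring B fluoroaldehyde (2-fluoro-4,6-dimethoxybenzaldehyde)
Product: 3 A-B aldehyde [2,4-dimethoxy-6-(2,4,6-trimethoxyphenoxy)benzaldehyde]
Conditions: K2CO3, DMF, 110 °C, Ar
Reagents that add atoms: none
Why: Nucleophilic aromatic substitution (SNAr) in which the ortho formyl group stabilises the Meisenheimer adduct and fluoride leaves, both methoxy groups being meta to the reacting carbon and so not deactivating it.

Step 2
Reactants: 3 A-B aldehyde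
Product: 5 A-B phenol [2,4-dimethoxy-6-(2,4,6-trimethoxyphenoxy)phenol], via aryl formate 4 (not isolated)
Conditions: mCPBA, CH2Cl2, 0 °C to rt; then K2CO3 (cat.), MeOH, rt, Ar
Reagents that add atoms: mCPBA, O=C(OO)c1cccc(Cl)c1
Why: Dakin-type Baeyer–Villiger oxidation in which the electron-rich aryl group migrates to oxygen to give formate 4, whose methanolysis frees the phenol while methyl and diaryl ethers stay intact.

Step 3
Reactants: 5 A-B phenol; 6 ring C fluoroaldehyde (4-fluoro-2,6-dimethoxybenzaldehyde)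
Product: 7 A-B-C aldehyde [4-[2,4-dimethoxy-6-(2,4,6-trimethoxyphenoxy)phenoxy]-2,6-dimethoxybenzaldehyde]
Conditions: Cs2CO3, DMSO, 120 °C, Ar
Reagents that add atoms: none
Why: SNAr para to the formyl group, which tolerates the doubly ortho-substituted caesium phenoxide because the fluorinated carbon is unhindered and the methoxy groups are meta to it.

Step 4
Reactants: 7 A-B-C aldehyde
Product: 9 A-B-C phenol ArOH [4-[2,4-dimethoxy-6-(2,4,6-trimethoxyphenoxy)phenoxy]-2,6-dimethoxyphenol], via aryl formate 8 (not isolated)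
Conditions: mCPBA, CH2Cl2, 0 °C to rt; then K2CO3 (cat.), MeOH, rt, Ar
Reagents that add atoms: mCPBA, O=C(OO)c1cccc(Cl)c1
Why: Second Dakin-type Baeyer–Villiger oxidation, the 2,6-dimethoxyaryl group migrating readily, which places the ring C oxygen between its two methoxy groups.

Step 5
Reactants: 9 A-B-C phenol; 10 trichloroethylene
Product: 11 dichlorovinyl ether [ArO–CCl=CHCl, (E)-1,2-dichloroethenyl ether of 9]
Conditions: K2CO3, DMF, 70 °C
Reagents that add atoms: none
Why: Elimination–addition: base converts trichloroethylene into dichloroacetylene in the flask, and anti addition of the phenoxide with protonation gives the (E)-1,2-dichlorovinyl ether, the standard entry to ynol ethers.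

Step 6
Reactants: 11 dichlorovinyl ether; 12 dimethyl squarate
Product: 16 alkynyl cyclobutenone [racemic 4-(ArO-ethynyl)-2,3,4-trimethoxycyclobut-2-en-1-one], via chloroethynyl ether 13 (not isolated), via lithium aryloxyacetylide 14 (not isolated), via lithium alkoxide 15 (not isolated)
Conditions: n-BuLi (2.1 equiv), THF, −78 to −40 °C; 12, −78 °C; MeOTf, −78 to 0 °C
Reagents that add atoms: methyl triflate, COS(=O)(=O)C(F)(F)F
Why: Dehydrochlorination to 13 and chlorine–lithium exchange give acetylide 14, which cannot lose aryloxide, and its 1,2-addition to one squarate carbonyl (acetylide addition to a ketone) followed by O-methylation of alkoxide 15 sets the quaternary carbon as a racemate that step 8 erases.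

Step 7
Reactants: 16 alkynyl cyclobutenone
Product: 17 key-step precursor [racemic 4-[(Z)-2-(ArO)ethenyl]-2,3,4-trimethoxycyclobut-2-en-1-one]
Conditions: H2 (1 atm), Pd/CaCO3 poisoned with Pb(OAc)2, quinoline, EtOAc, rt
Reagents that add atoms: none
Why: Lindlar semihydrogenation adds both hydrogens to the same face of the alkyne and so gives the Z enol ether, while the tetrasubstituted ring alkene, the ketone and the aryl ethers are not reduced and the neutral medium spares the acid-labile enol ether.

Step 8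
Reactants: 17 key-step precursor
Product: 20 A-B-C-D phenol [6-(ArO)-2,3,4-trimethoxyphenol, ring D C2 hydroxyl free], via dienylketene 18 (not isolated), via cyclohexadienone 19 (not isolated)
Conditions: p-xylene (degassed, dilute), 138 °C, Ar
Reagents that add atoms: none
Why: Heating causes a conrotatory 4π electrocyclic opening of the bond between the carbonyl carbon and the quaternary carbon of the cyclobutenone, giving dienylketene 18. A disrotatory 6π electrocyclisation then joins the ketene carbon to the aryloxy-bearing vinyl carbon; this six-membered closure forms the ring D C1–C2 bond and gives dienone 19, whose enolisation aromatises ring D. The closest known reaction type is the Moore ring expansion of 4-alkenyl-4-alkoxycyclobutenones to monoprotected hydroquinones. No stereocentre survives, since the quaternary carbon of 17 becomes sp2 and the CH(OAr) carbon of 19 is lost on tautomerisation. The selectivity needed is inward rotation of the vinyl group during the opening, which the C4 methoxy donor secures by its strong preference to rotate outward, and the linear ketene terminus leaves room for the inward-pointing oxygen of the Z enol ether. Because the ketone oxygen is the only one of the five not carried as a methyl ether, the resulting phenol is free exactly at ring D C2.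

Step 9
Reactants: 20 A-B-C-D phenol; 21 3,4,5-trimethoxyphenylboronic acid
Product: 22 permethylated pentamer [1-(ArO)-3,4,5-trimethoxy-2-(3,4,5-trimethoxyphenoxy)benzene]
Conditions: Cu(OAc)2, pyridine, 4 Å MS, CH2Cl2, air, rt
Reagents that add atoms: none
Why: Chan–Lam oxidative O-arylation, in which the phenoxide binds divalent copper, the aryl group is transferred from boron and C–O reductive elimination from trivalent copper forms the ring D–O–ring E bond at room temperature without touching the ethers.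

Step 10
Reactants: 22 permethylated pentamer
Product: 23 target CNP0243665.0 (tridecahydroxy pentaaryl tetraether)
Conditions: BBr3 (20 equiv), CH2Cl2, −78 °C to rt; then MeOH, H2O, Ar
Reagents that add atoms: none
Why: Lewis acid-mediated ether cleavage in which BBr3 coordinates each methoxy oxygen and bromide removes the methyl group by SN2, the four diaryl ether links having no sp3 carbon to attack, so that hydrolysis of the aryl borates releases all thirteen hydroxyls.

**Compound list**

1 | 2,4,6-trimethoxyphenol | COc1cc(OC)c(O)c(OC)c1 | starting material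
2 | 2-fluoro-4,6-dimethoxybenzaldehyde | O=Cc1c(F)cc(OC)cc1OC | starting material
3 | 2,4-dimethoxy-6-(2,4,6-trimethoxyphenoxy)benzaldehyde | O=Cc1c(Oc2c(OC)cc(OC)cc2OC)cc(OC)cc1OC | intermediate
4 | 2,4-dimethoxy-6-(2,4,6-trimethoxyphenoxy)phenyl formate | O=COc1c(Oc2c(OC)cc(OC)cc2OC)cc(OC)cc1OC | intermediate
5 | 2,4-dimethoxy-6-(2,4,6-trimethoxyphenoxy)phenol | Oc1c(Oc2c(OC)cc(OC)cc2OC)cc(OC)cc1OC | intermediate
6 | 4-fluoro-2,6-dimethoxybenzaldehyde | O=Cc1c(OC)cc(F)cc1OC | starting material
7 | 4-[2,4-dimethoxy-6-(2,4,6-trimethoxyphenoxy)phenoxy]-2,6-dimethoxybenzaldehyde | O=Cc1c(OC)cc(Oc2c(Oc3c(OC)cc(OC)cc3OC)cc(OC)cc2OC)cc1OC | intermediate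
8 | 4-[2,4-dimethoxy-6-(2,4,6-trimethoxyphenoxy)phenoxy]-2,6-dimethoxyphenyl formate | O=COc1c(OC)cc(Oc2c(Oc3c(OC)cc(OC)cc3OC)cc(OC)cc2OC)cc1OC | intermediate
9 | 4-[2,4-dimethoxy-6-(2,4,6-trimethoxyphenoxy)phenoxy]-2,6-dimethoxyphenol (ArOH) | Oc1c(OC)cc(Oc2c(Oc3c(OC)cc(OC)cc3OC)cc(OC)cc2OC)cc1OC | intermediate
10 | trichloroethylene | ClC=C(Cl)Cl | starting material
11 | (E)-1,2-dichloroethenyl ether of 9 (ArO–CCl=CHCl) | Cl/C=C(/Cl)Oc1c(OC)cc(Oc2c(Oc3c(OC)cc(OC)cc3OC)cc(OC)cc2OC)cc1OC | intermediate
12 | dimethyl squarate (3,4-dimethoxycyclobut-3-ene-1,2-dione) | COC1=C(OC)C(=O)C1=O | starting material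
13 | chloroethynyl ether of 9 (ArO–C≡C–Cl) | ClC#COc1c(OC)cc(Oc2c(Oc3c(OC)cc(OC)cc3OC)cc(OC)cc2OC)cc1OC | intermediate
14 | lithium aryloxyacetylide (ArO–C≡C–Li) | [Li]C#COc1c(OC)cc(Oc2c(Oc3c(OC)cc(OC)cc3OC)cc(OC)cc2OC)cc1OC | intermediate
15 | lithium 1-(ArO-ethynyl)-2,3-dimethoxy-4-oxocyclobut-2-en-1-olate (racemic) | COC1=C(OC)C(O[Li])(C#COc2c(OC)cc(Oc3c(Oc4c(OC)cc(OC)cc4OC)cc(OC)cc3OC)cc2OC)C1=O | intermediate
16 | 4-(ArO-ethynyl)-2,3,4-trimethoxycyclobut-2-en-1-one (racemic) | COC1=C(OC)C(OC)(C#COc2c(OC)cc(Oc3c(Oc4c(OC)cc(OC)cc4OC)cc(OC)cc3OC)cc2OC)C1=O | intermediate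
17 | 4-[(Z)-2-(ArO)ethenyl]-2,3,4-trimethoxycyclobut-2-en-1-one (racemic) | COC1=C(OC)C(OC)(/C=C\Oc2c(OC)cc(Oc3c(Oc4c(OC)cc(OC)cc4OC)cc(OC)cc3OC)cc2OC)C1=O | intermediate
18 | (3Z,5Z)-6-(ArO)-2,3,4-trimethoxyhexa-1,3,5-trien-1-one (dienylketene) | O=C=C(OC)/C(OC)=C(OC)\C=C/Oc1c(OC)cc(Oc2c(Oc3c(OC)cc(OC)cc3OC)cc(OC)cc2OC)cc1OC | intermediate
19 | 6-(ArO)-2,3,4-trimethoxycyclohexa-2,4-dien-1-one (racemic) | O=C1C(Oc2c(OC)cc(Oc3c(Oc4c(OC)cc(OC)cc4OC)cc(OC)cc3OC)cc2OC)C=C(OC)C(OC)=C1OC | intermediate
20 | 6-(ArO)-2,3,4-trimethoxyphenol (A-B-C-D phenol, ring D C2 hydroxyl free) | Oc1c(OC)c(OC)c(OC)cc1Oc2c(OC)cc(Oc3c(Oc4c(OC)cc(OC)cc4OC)cc(OC)cc3OC)cc2OC | intermediate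
21 | 3,4,5-trimethoxyphenylboronic acid | COc1cc(B(O)O)cc(OC)c1OC | starting material
22 | 1-(ArO)-3,4,5-trimethoxy-2-(3,4,5-trimethoxyphenoxy)benzene (tridecamethyl ether of the target) | COc1cc(Oc2c(OC)c(OC)c(OC)cc2Oc3c(OC)cc(Oc4c(Oc5c(OC)cc(OC)cc5OC)cc(OC)cc4OC)cc3OC)cc(OC)c1OC | intermediate
23 | CNP0243665.0 | Oc1cc(O)c(Oc2cc(O)cc(O)c2Oc2cc(O)c(Oc3cc(O)c(O)c(O)c3Oc3cc(O)c(O)c(O)c3)c(O)c2)c(O)c1 | target

**Step count.** Total steps: 10. Longest linear sequence: 10 steps (1 to 23).

**Steps most likely to fail**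

1. Step 8. The 6π closure of the Z-configured dienylketene may be slow, so that the ketene is diverted (dimerisation, capture by adventitious water) or the enol ether is cleaved on prolonged heating. The fallback sets out from phenol 9 and builds ring D by a coupling/oxidation sequence of known type. Rieche formylation of commercial 5-bromo-1,2,3-trimethoxybenzene (Cl2CHOMe, TiCl4, CH2Cl2, 0 °C) should give 6-bromo-2,3,4-trimethoxybenzaldehyde F1. Ullmann coupling of 9 with F1 (CuI, picolinic acid, K3PO4, DMSO, 90 °C), assisted by the ortho formyl group, should give 6-(ArO)-2,3,4-trimethoxybenzaldehyde F2. Oxidation with mCPBA to 6-(ArO)-2,3,4-trimethoxyphenyl formate F3 and methanolysis (K2CO3, MeOH) return to the route at 20.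

2. Step 10. Ether cleavage may stop short at some of the thirteen sites, and the pyrogallol-type rings D and E may oxidise in air during isolation of the free polyphenol. The fallback sets out from 22. The methyl ethers are cleaved with the hard acid/soft nucleophile pair AlCl3/EtSH in CH2Cl2, and the crude polyphenol is acetylated in the same flask (Ac2O, pyridine) to the tridecaacetate of the target F7, which is stable and can be purified by chromatography. Acid-catalysed methanolysis of F7 (HCl from AcCl, degassed MeOH, rt) then returns to the route at 23.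

3. Step 9. Aryl transfer to copper may be slow with the doubly ortho-substituted phenol, allowing oxidation of the electron-rich phenol and protodeboronation or homocoupling of 21 to compete. The fallback is copper-free and sets out from 20. SNAr with fluoroaldehyde 6 (Cs2CO3, DMSO, 120 °C) should give 4-[6-(ArO)-2,3,4-trimethoxyphenoxy]-2,6-dimethoxybenzaldehyde F4. Oxidation with mCPBA gives 4-[6-(ArO)-2,3,4-trimethoxyphenoxy]-2,6-dimethoxyphenyl formate F5, and methanolysis gives 4-[6-(ArO)-2,3,4-trimethoxyphenoxy]-2,6-dimethoxyphenol F6. O-Methylation of F6 (MeI, K2CO3, acetone) returns to the route at 22.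

**Further compounds**

F1 | step 8 | 6-bromo-2,3,4-trimethoxybenzaldehyde | O=Cc1c(Br)cc(OC)c(OC)c1OC
F2 | step 8 | 6-(ArO)-2,3,4-trimethoxybenzaldehyde | O=Cc1c(OC)c(OC)c(OC)cc1Oc2c(OC)cc(Oc3c(Oc4c(OC)cc(OC)cc4OC)cc(OC)cc3OC)cc2OC
F3 | step 8 | 6-(ArO)-2,3,4-trimethoxyphenyl formate | O=COc1c(OC)c(OC)c(OC)cc1Oc2c(OC)cc(Oc3c(Oc4c(OC)cc(OC)cc4OC)cc(OC)cc3OC)cc2OC
F4 | step 9 | 4-[6-(ArO)-2,3,4-trimethoxyphenoxy]-2,6-dimethoxybenzaldehyde | O=Cc1c(OC)cc(Oc2c(OC)c(OC)c(OC)cc2Oc3c(OC)cc(Oc4c(Oc5c(OC)cc(OC)cc5OC)cc(OC)cc4OC)cc3OC)cc1OC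
F5 | step 9 | 4-[6-(ArO)-2,3,4-trimethoxyphenoxy]-2,6-dimethoxyphenyl formate | O=COc1c(OC)cc(Oc2c(OC)c(OC)c(OC)cc2Oc3c(OC)cc(Oc4c(Oc5c(OC)cc(OC)cc5OC)cc(OC)cc4OC)cc3OC)cc1OC
F6 | step 9 | 4-[6-(ArO)-2,3,4-trimethoxyphenoxy]-2,6-dimethoxyphenol | Oc1c(OC)cc(Oc2c(OC)c(OC)c(OC)cc2Oc3c(OC)cc(Oc4c(Oc5c(OC)cc(OC)cc5OC)cc(OC)cc4OC)cc3OC)cc1OC
F7 | step 10 | tridecaacetate of the target | CC(=O)Oc1cc(OC(C)=O)c(Oc2cc(OC(C)=O)cc(OC(C)=O)c2Oc2cc(OC(C)=O)c(Oc3cc(OC(C)=O)c(OC(C)=O)c(OC(C)=O)c3Oc3cc(OC(C)=O)c(OC(C)=O)c(OC(C)=O)c3)c(OC(C)=O)c2)c(OC(C)=O)c1
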